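**Plan**

- Cuts, in retrosynthetic order: the C14=C15 enol ether (back to a C15 lactol) and the C6–OAc bond; the O–C15 bond of ring D (back to a C15 ester and a C16 silyl ether); O9–C13 and C14–C15 together (ring C); the C9–O bond (back to an 8-en-7-one); C12–C13 (sp3–sp2 coupling).
- Enabling feature: C13, the spiro atom shared by rings C and D, carries the ring C ether oxygen and the CH2 arm C14 that ends in carbonyl-level C15. This is the pattern left when an oxygen and CO add across a 1,1-disubstituted C13=C14 alkene lying γ,δ to the C9 hydroxyl.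
- Forward: rings A and B come intact from (+)-sclareolide; the C13/C14/C16 unit is joined at C12; ring B is oxidised to the 9α-hydroxy-7-ketone; ring C closes by oxypalladation–carbonylation; ring D closes as a methyl lactol ether and is dehydrated to the enol ether last.
- Stereochemistry: C5 and C10 from sclareolide; C9 from α-face nucleophilic epoxidation of the enone; C8 thermodynamic (equatorial methyl); C13 from the chiral bis(oxazoline) on palladium; C6 from α-face epoxidation of the Δ6 enol acetate and thermal acyloxy shift with inversion.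

Key step: step 9

Remark: labdane numbering is used (ring B C5–C10, ring C O–C9–C11–C12–C13, ring D C13–C14–C15–O–C16); Bn-BOXAX is 2,2'-bis(4-benzyl-4,5-dihydrooxazol-2-yl)-1,1'-binaphthyl (axis and centres of like configuration), and the enantiomer that gives the (13R) product in step 9 is chosen by a test run.

**Route**

Step 1
Reactants: 1 2-bromoprop-2-en-1-ol
Product: 2 tert-butyl[(2-bromoprop-2-en-1-yl)oxy]dimethylsilane
Conditions: TBSCl, imidazole, CH2Cl2, 0 °C → rt
Reagents that add atoms: tert-butyldimethylsilyl chloride, CC(C)(C)[Si](C)(C)Cl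
Why: Imidazole-promoted O-silylation of a primary alcohol is routine and masks the oxygen of the vinyl bromide partner for the organozinc, base and reductant steps ahead.

Step 2
Reactants: 3 (+)-sclareolide
Product: 4 methyl 13,14,15,16-tetranorlabd-8-en-12-oate
Conditions: conc. H2SO4, MeOH, rt
Reagents that add atoms: methanol, CO
Why: Acid-mediated lactone methanolysis with E1 loss of the tertiary C8 oxygen (Fischer esterification plus Zaitsev elimination) should settle under equilibrating conditions on the tetrasubstituted Δ8 alkene, with minor Δ7 and exocyclic isomers removable on AgNO3-impregnated silica and C5 and C10 untouched.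

Step 3
Reactants: 4 methyl 13,14,15,16-tetranorlabd-8-en-12-oate
Product: 5 13,14,15,16-tetranorlabd-8-en-12-ol
Conditions: LiAlH4, THF, 0 °C
Reagents that add atoms: none
Why: Hydride reduction of the ester gives the primary alcohol while the tetrasubstituted alkene is inert.

Step 4
Reactants: 5 13,14,15,16-tetranorlabd-8-en-12-ol
Product: 6 12-iodo-13,14,15,16-tetranorlabd-8-ene
Conditions: I2, PPh3, imidazole, CH2Cl2, 0 °C → rt
Reagents that add atoms: iodine, [I][I]
Why: Appel-type iodination of an unhindered primary alcohol runs under neutral conditions that leave the alkene in place.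

Step 5
Reactants: 6 12-iodo-13,14,15,16-tetranorlabd-8-ene; 2 tert-butyl[(2-bromoprop-2-en-1-yl)oxy]dimethylsilane
Product: 8 16-(tert-butyldimethylsilyloxy)-15-norlabda-8,13(14)-diene, via alkylzinc iodide 7 (not isolated)
Conditions: Zn dust, LiCl, THF, 40 °C; then 2, PdCl2(dppf) (3 mol %), THF, 50 °C
Reagents that add atoms: none
Why: Direct zinc insertion into the primary iodide followed by Negishi cross-coupling joins C12 to the sp2 carbon C13, the vinyl bromide serving as the electrophile so that no 2-metallated allyl silyl ether, prone to silyl migration, is ever formed.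

Step 6
Reactants: 8 16-(tert-butyldimethylsilyloxy)-15-norlabda-8,13(14)-diene
Product: 9 16-(tert-butyldimethylsilyloxy)-15-norlabda-8,13(14)-dien-7-one
Conditions: CrO3, 3,5-dimethylpyrazole, CH2Cl2, −20 °C
Reagents that add atoms: chromium trioxide, O=[Cr](=O)=O
Why: Allylic oxidation by the CrO3–3,5-dimethylpyrazole complex should attack the electron-rich tetrasubstituted ring alkene at its ring methylene C7, the usual site in Δ8 drimanes and labdanes, in preference to the electron-poorer 1,1-disubstituted allyl ether alkene.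

Step 7
Reactants: 9 16-(tert-butyldimethylsilyloxy)-15-norlabda-8,13(14)-dien-7-one
Product: 10 8α,9α-epoxy-16-(tert-butyldimethylsilyloxy)-15-norlabd-13(14)-en-7-one
Conditions: 30% H2O2, NaOH, MeOH, 0 °C → rt
Reagents that add atoms: hydrogen peroxide, OO
Why: Weitz–Scheffer nucleophilic epoxidation touches only the enone, and hydroperoxide should add axially to C9 on the α face, anti to the angular C10 methyl, so that the epoxide oxygen and hence the later C9 oxygen is α.

Step 8
Reactants: 10 8α,9α-epoxy-16-(tert-butyldimethylsilyloxy)-15-norlabd-13(14)-en-7-one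
Product: 11 9α-hydroxy-16-(tert-butyldimethylsilyloxy)-15-norlabd-13(14)-en-7-one (8α-methyl)
Conditions: SmI2 (2.2 equiv), THF–MeOH, −78 °C
Reagents that add atoms: none
Why: Single-electron reductive opening of the α,β-epoxy ketone by SmI2 cleaves the C8–O bond next to the carbonyl and keeps the 9α-hydroxyl, and protonation of the enolate or equilibration of the epimerisable C8 centre should leave the equatorial 8α-methyl group.

Step 9
Reactants: 11 9α-hydroxy-16-(tert-butyldimethylsilyloxy)-15-norlabd-13(14)-en-7-one (8α-methyl)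
Product: 12 methyl (13R)-9α,13-epoxy-7-oxo-16-(tert-butyldimethylsilyloxy)labdan-15-oate
Conditions: Pd(OCOCF3)2 (10 mol %), Bn-BOXAX (40 mol %, enantiomer matched to the required C13 configuration), p-benzoquinone (4 equiv), CO (1 atm), MeOH, rt
Reagents that add atoms: carbon monoxide, [C-]#[O+]; methanol, CO
Why: The ligated divalent palladium binds the C13=C14 alkene, the 9α-hydroxyl adds to the more substituted carbon C13 (Wacker-type oxypalladation), the neopentyl C14–palladium bond inserts CO, and methanolysis of the acylpalladium releases the ester and zerovalent palladium, which benzoquinone reoxidises. The closest known reaction type is the intramolecular alkoxycarbonylation of γ-hydroxy alkenes to oxolan-2-ylacetates, including its enantioselective bis(oxazoline) variant on 1,1-disubstituted alkenes. Ring C closes in the 5-exo-trig mode. The one new stereocentre, C13, is set by the alkene face that the chiral bis(oxazoline)–palladium unit presents to the fixed axial 9α-oxygen, placing C14 on the ring C face syn to C10 (13R); the substrate's own bias between the CH2 and CH2OSi termini is expected to be small, so the ligand is the controlling element. The step needs Markovnikov 5-exo rather than 6-endo attack, which the 1,1-disubstitution secures, and carbonylation rather than β-hydride elimination, which the fully substituted C13 secures; the near-neutral quinone conditions should spare the silyl ether and the β-hydroxy ketone.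

Step 10
Reactants: 12 methyl (13R)-9α,13-epoxy-7-oxo-16-(tert-butyldimethylsilyloxy)labdan-15-oate
Product: 13 (13R)-9α,13-epoxy-16-(tert-butyldimethylsilyloxy)labdane-7,15-diol (C7 epimers)
Conditions: LiAlH4, THF, 0 °C
Reagents that add atoms: none
Why: Hydride reduction takes the ester to the C15 primary alcohol and unavoidably the C7 ketone to a secondary alcohol, whose configuration does not matter because it is reoxidised in the next step.

Step 11
Reactants: 13 (13R)-9α,13-epoxy-16-(tert-butyldimethylsilyloxy)labdane-7,15-diol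
Product: 14 (13R)-9α,13-epoxy-7-oxo-16-(tert-butyldimethylsilyloxy)labdan-15-al
Conditions: Dess–Martin periodinane, NaHCO3, CH2Cl2, rt
Reagents that add atoms: none
Why: Buffered Dess–Martin oxidation converts both alcohols in one operation, restoring the C7 ketone and bringing C15 to the aldehyde level under conditions too mild to eliminate the β-alkoxy aldehyde.

Step 12
Reactants: 14 (13R)-9α,13-epoxy-7-oxo-16-(tert-butyldimethylsilyloxy)labdan-15-al
Product: 15 (13R)-9α,13:15,16-diepoxy-15-methoxylabdan-7-one (C15 anomers)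
Conditions: CSA (cat.), MeOH, rt
Reagents that add atoms: methanol, CO
Why: Acid-catalysed methanolysis removes the primary silyl ether, and the freed C16 hydroxyl closes on the C15 aldehyde (5-exo hemiacetalisation then Fischer-type acetal exchange) to give ring D as a methyl lactol ether that will tolerate the enolate and oxidation chemistry at C6.

Step 13
Reactants: 15 (13R)-9α,13:15,16-diepoxy-15-methoxylabdan-7-one
Product: 17 (13R)-9α,13:15,16-diepoxy-15-methoxylabd-6-en-7-yl acetate, via lithium enolate 16 (not isolated)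
Conditions: LiN(iPr)2 (1.1 equiv), THF, −78 °C; then Ac2O, −78 → 0 °C
Reagents that add atoms: acetic anhydride, CC(=O)OC(C)=O
Why: Kinetic deprotonation by the hindered amide should take the C6 methylene rather than the tertiary C8–H next to quaternary C9, and O-acetylation of the lithium enolate with acetic anhydride (classical kinetic enol acetate formation) fixes the Δ6 regiochemistry.

Step 14
Reactants: 17 (13R)-9α,13:15,16-diepoxy-15-methoxylabd-6-en-7-yl acetate
Product: 19 (13R)-6β-acetoxy-9α,13:15,16-diepoxy-15-methoxylabdan-7-one, via enol acetate epoxide 18 (not isolated)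
Conditions: dimethyldioxirane, acetone, 0 °C; evaporate; PhMe, 110–140 °C
Reagents that add atoms: dimethyldioxirane, CC1(C)OO1
Why: Neutral epoxidation should occur on the α face of the enol acetate, away from the axial methyls on C4 and C10, and the thermal enol ester epoxide rearrangement then shifts the acetoxy group from C7 to C6 intramolecularly with inversion, leaving it 6β (axial) as the C7 ketone is regenerated.

Step 15
Reactants: 19 (13R)-6β-acetoxy-9α,13:15,16-diepoxy-15-methoxylabdan-7-one
Product: 20 (13R)-6β-acetoxy-9α,13:15,16-diepoxy-15-hydroxylabdan-7-one (lactol)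
Conditions: AcOH–H2O–THF (3:1:1), 45 °C
Reagents that add atoms: water, O
Why: Mild acid hydrolysis of the furanoside-type methyl acetal unmasks the lactol under conditions that the acetate, the ring C ether and the C6 and C8 centres should withstand.

Step 16
Reactants: 20 (13R)-6β-acetoxy-9α,13:15,16-diepoxy-15-hydroxylabdan-7-one
Product: 22 (13R)-6β-acetoxy-9α,13:15,16-diepoxylabd-14-en-7-one, via lactol mesylate 21 (not isolated)
Conditions: MsCl, Et3N (excess), CH2Cl2, 0 → 40 °C
Reagents that add atoms: none
Why: Sulfonylation of the lactol hydroxyl and amine-mediated elimination through the oxocarbenium ion (the standard lactol-to-glycal dehydration) should form the C14=C15 enol ether under basic conditions that spare the acid-labile spiro enol ether and the axial α-acetoxy ketone.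

**Compound list**

1 | 2-bromoprop-2-en-1-ol | OCC(Br)=C | starting material
2 | tert-butyl[(2-bromoprop-2-en-1-yl)oxy]dimethylsilane | C=C(Br)CO[Si](C)(C)C(C)(C)C | intermediate
3 | (+)-sclareolide | C1C[C@@](C)(OC(=O)C3)[C@H]3[C@@]2(C)CCCC(C)(C)[C@H]12 | starting material
4 | methyl 13,14,15,16-tetranorlabd-8-en-12-oate | C1CC(C)=C(CC(=O)OC)[C@@]2(C)CCCC(C)(C)[C@H]12 | intermediate
5 | 13,14,15,16-tetranorlabd-8-en-12-ol | C1CC(C)=C(CCO)[C@@]2(C)CCCC(C)(C)[C@H]12 | intermediate
6 | 12-iodo-13,14,15,16-tetranorlabd-8-ene | C1CC(C)=C(CCI)[C@@]2(C)CCCC(C)(C)[C@H]12 | intermediate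
7 | (13,14,15,16-tetranorlabd-8-en-12-yl)zinc iodide | C1CC(C)=C(CC[Zn]I)[C@@]2(C)CCCC(C)(C)[C@H]12 | intermediate (not isolated)
8 | 16-(tert-butyldimethylsilyloxy)-15-norlabda-8,13(14)-diene | C1CC(C)=C(CCC(=C)CO[Si](C)(C)C(C)(C)C)[C@@]2(C)CCCC(C)(C)[C@H]12 | intermediate
9 | 16-(tert-butyldimethylsilyloxy)-15-norlabda-8,13(14)-dien-7-one | C1C(=O)C(C)=C(CCC(=C)CO[Si](C)(C)C(C)(C)C)[C@@]2(C)CCCC(C)(C)[C@H]12 | intermediate
10 | 8α,9α-epoxy-16-(tert-butyldimethylsilyloxy)-15-norlabd-13(14)-en-7-one (8β-methyl) | C1C(=O)[C@@]3(C)O[C@@]3(CCC(=C)CO[Si](C)(C)C(C)(C)C)[C@@]2(C)CCCC(C)(C)[C@H]12 | intermediate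
11 | 9α-hydroxy-16-(tert-butyldimethylsilyloxy)-15-norlabd-13(14)-en-7-one (8α-methyl, 8β-H) | C1C(=O)[C@@H](C)[C@](O)(CCC(=C)CO[Si](C)(C)C(C)(C)C)[C@@]2(C)CCCC(C)(C)[C@H]12 | intermediate
12 | methyl (13R)-9α,13-epoxy-7-oxo-16-(tert-butyldimethylsilyloxy)labdan-15-oate | C1C(=O)[C@@H](C)[C@]2(CC[C@@](CC(=O)OC)(CO[Si](C)(C)C(C)(C)C)O2)[C@@]2(C)CCCC(C)(C)[C@H]12 | intermediate
13 | (13R)-9α,13-epoxy-16-(tert-butyldimethylsilyloxy)labdane-7,15-diol (C7 epimers) | C1C(O)[C@@H](C)[C@]2(CC[C@@](CCO)(CO[Si](C)(C)C(C)(C)C)O2)[C@@]2(C)CCCC(C)(C)[C@H]12 | intermediate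
14 | (13R)-9α,13-epoxy-7-oxo-16-(tert-butyldimethylsilyloxy)labdan-15-al | C1C(=O)[C@@H](C)[C@]2(CC[C@@](CC=O)(CO[Si](C)(C)C(C)(C)C)O2)[C@@]2(C)CCCC(C)(C)[C@H]12 | intermediate
15 | (13R)-9α,13:15,16-diepoxy-15-methoxylabdan-7-one (C15 anomers) | C1C(=O)[C@@H](C)[C@]2(CC[C@]3(CC(OC)OC3)O2)[C@@]2(C)CCCC(C)(C)[C@H]12 | intermediate
16 | lithium Δ6-enolate of 15 | C1=C(O[Li])[C@@H](C)[C@]2(CC[C@]3(CC(OC)OC3)O2)[C@@]2(C)CCCC(C)(C)[C@H]12 | intermediate (not isolated)
17 | (13R)-9α,13:15,16-diepoxy-15-methoxylabd-6-en-7-yl acetate | C1=C(OC(C)=O)[C@@H](C)[C@]2(CC[C@]3(CC(OC)OC3)O2)[C@@]2(C)CCCC(C)(C)[C@H]12 | intermediate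
18 | (13R)-7β-acetoxy-6α,7α:9α,13:15,16-triepoxy-15-methoxylabdane | [C@@H]14O[C@@]4(OC(C)=O)[C@@H](C)[C@]2(CC[C@]3(CC(OC)OC3)O2)[C@@]2(C)CCCC(C)(C)[C@H]12 | intermediate (not isolated)
19 | (13R)-6β-acetoxy-9α,13:15,16-diepoxy-15-methoxylabdan-7-one | CC(=O)O[C@@H]1C(=O)[C@@H](C)[C@]2(CC[C@]3(CC(OC)OC3)O2)[C@@]2(C)CCCC(C)(C)[C@H]12 | intermediate
20 | (13R)-6β-acetoxy-9α,13:15,16-diepoxy-15-hydroxylabdan-7-one (lactol) | CC(=O)O[C@@H]1C(=O)[C@@H](C)[C@]2(CC[C@]3(CC(O)OC3)O2)[C@@]2(C)CCCC(C)(C)[C@H]12 | intermediate
21 | 15-O-methanesulfonate of lactol 20 | CC(=O)O[C@@H]1C(=O)[C@@H](C)[C@]2(CC[C@]3(CC(OS(C)(=O)=O)OC3)O2)[C@@]2(C)CCCC(C)(C)[C@H]12 | intermediate (not isolated)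
22 | (13R)-6β-acetoxy-9α,13:15,16-diepoxylabd-14-en-7-one (CNP0224709.1) | CC(=O)O[C@@H]1C(=O)[C@@H](C)[C@]2(CC[C@]3(C=COC3)O2)[C@@]2(C)CCCC(C)(C)[C@H]12 | target

**Step count**

Total steps: 16. Longest linear sequence: 15 steps (steps 2–16, from (+)-sclareolide 3 to 22).

**Steps most likely to fail, with fallbacks**

Step 9. The palladium-bound alkene may be attacked with little discrimination between its two faces, because its CH2 and CH2OSi termini differ little in size and the substrate offers no strong bias. The hindered tertiary hydroxyl may also add too slowly to outrun catalyst decay. The fallback sets out from 11 and comes back at 15, replacing steps 9–12 by reagent-controlled epoxide chemistry. The silyl group of 11 is removed with HF·pyridine to give 9α,16-dihydroxy-15-norlabd-13(14)-en-7-one F1. Sharpless asymmetric epoxidation (Ti(OiPr)4, D-(−)-diethyl tartrate, t-BuOOH, CH2Cl2, −20 °C; the tartrate antipode that the usual mnemonic assigns to the required face) should set C13 in the (13R)-13,14-epoxy alcohol F2. The primary hydroxyl is silylated again (TBSCl, imidazole) to give the epoxy silyl ether F3. CSA in CH2Cl2 then lets the 9α-hydroxyl open the epoxide at the tertiary carbon C13 in the 5-exo mode with inversion, closing ring C in the 14-hydroxy oxolane F4, whose free CH2OH is C14. Dess–Martin oxidation gives the aldehyde F5. A Wittig reaction with Ph3P=CHOMe (from the phosphonium chloride and KN(SiMe3)2, one equivalent at −78 °C so that the hindered C7 ketone is left alone) adds C15 as the methyl enol ether F6. CSA in methanol removes the silyl group and closes ring D on the protonated enol ether, giving 15.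

Step 6. Hydrogen abstraction at the allylic positions of the side-chain alkene (C12, C16) or at C11 may compete with oxidation at C7, and the allylic silyl ether may be oxidised as well. The fallback sets out from 5 and comes back at 9, replacing steps 4–6 by oxidising ring B before the second alkene is present. Acetylation of 5 (Ac2O, pyridine) gives the homoallylic acetate F7. The same CrO3–3,5-dimethylpyrazole oxidation, now on a substrate with a single alkene, gives the enone acetate F8. K2CO3 in MeOH releases the enone alcohol F9, and iodination (I2, PPh3, imidazole) gives the enone iodide F10. Zinc insertion (Zn, LiCl, THF), which tolerates the enone, gives the alkylzinc iodide F11, and Negishi coupling with 2 (PdCl2(dppf)) returns to 9.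

Step 13. Deprotonation at C8 may compete with deprotonation at C6, and a C8 enolate would expel the ring C oxygen from C9 by β-elimination; part of the enolate may also be acetylated on carbon. The fallback sets out from 15 and comes back at 16, and so at 17. The ketone is deprotonated with LiN(iPr)2 in the presence of Me3SiCl at −78 °C (internal quench), so that each enolate is silylated as it forms, giving the Δ6 trimethylsilyl enol ether F12. Any C8-derived isomer is trapped before it can eliminate and can be separated or hydrolysed back to 15. MeLi in THF at 0 °C then cleaves the O–Si bond of purified F12 to release the regiodefined lithium enolate 16, which is acetylated with Ac2O to give 17.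

**Further compounds**

F1 | step 9 | 9α,16-dihydroxy-15-norlabd-13(14)-en-7-one | C1C(=O)[C@@H](C)[C@](O)(CCC(=C)CO)[C@@]2(C)CCCC(C)(C)[C@H]12
F2 | step 9 | (13R)-13,14-epoxy-9α,16-dihydroxy-15-norlabdan-7-one | C1C(=O)[C@@H](C)[C@](O)(CC[C@@]4(CO)CO4)[C@@]2(C)CCCC(C)(C)[C@H]12
F3 | step 9 | 16-O-tert-butyldimethylsilyl ether of F2 | C1C(=O)[C@@H](C)[C@](O)(CC[C@@]4(CO[Si](C)(C)C(C)(C)C)CO4)[C@@]2(C)CCCC(C)(C)[C@H]12
F4 | step 9 | (13R)-9α,13-epoxy-14-hydroxy-16-(tert-butyldimethylsilyloxy)-15-norlabdan-7-one | C1C(=O)[C@@H](C)[C@]2(CC[C@@](CO)(CO[Si](C)(C)C(C)(C)C)O2)[C@@]2(C)CCCC(C)(C)[C@H]12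
F5 | step 9 | (13S)-9α,13-epoxy-7-oxo-16-(tert-butyldimethylsilyloxy)-15-norlabdan-14-al | C1C(=O)[C@@H](C)[C@]2(CC[C@@](C=O)(CO[Si](C)(C)C(C)(C)C)O2)[C@@]2(C)CCCC(C)(C)[C@H]12
F6 | step 9 | (13R)-9α,13-epoxy-15-methoxy-16-(tert-butyldimethylsilyloxy)labd-14-en-7-one (E/Z mixture) | C1C(=O)[C@@H](C)[C@]2(CC[C@@](C=COC)(CO[Si](C)(C)C(C)(C)C)O2)[C@@]2(C)CCCC(C)(C)[C@H]12
F7 | step 6 | 13,14,15,16-tetranorlabd-8-en-12-yl acetate | C1CC(C)=C(CCOC(C)=O)[C@@]2(C)CCCC(C)(C)[C@H]12
F8 | step 6 | 7-oxo-13,14,15,16-tetranorlabd-8-en-12-yl acetate | C1C(=O)C(C)=C(CCOC(C)=O)[C@@]2(C)CCCC(C)(C)[C@H]12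
F9 | step 6 | 12-hydroxy-13,14,15,16-tetranorlabd-8-en-7-one | C1C(=O)C(C)=C(CCO)[C@@]2(C)CCCC(C)(C)[C@H]12
F10 | step 6 | 12-iodo-13,14,15,16-tetranorlabd-8-en-7-one | C1C(=O)C(C)=C(CCI)[C@@]2(C)CCCC(C)(C)[C@H]12
F11 | step 6 | (7-oxo-13,14,15,16-tetranorlabd-8-en-12-yl)zinc iodide | C1C(=O)C(C)=C(CC[Zn]I)[C@@]2(C)CCCC(C)(C)[C@H]12
F12 | step 13 | (13R)-9α,13:15,16-diepoxy-15-methoxy-7-(trimethylsilyloxy)labd-6-ene | C1=C(O[Si](C)(C)C)[C@@H](C)[C@]2(CC[C@]3(CC(OC)OC3)O2)[C@@]2(C)CCCC(C)(C)[C@H]12
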